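**Plan**

1. Locants: plain for the 6-linked flavone, doubly primed for the 8-linked flavone, 4' and 4''' for the para carbons of the two pendant phenyl rings. Retrosynthetically, the O5 methyl, O5'' ethyl and two benzyl groups come off last. Ring C'' is cut at O1''–C2'' (cyclodehydration), C2''–C3'' (aroylation) and C4''–C4a'' (Fries acetylation), leaving a 2-arylphenol.
2. Ring A'' of that phenol is cut at C8''–C8a'' and C6''–C7''. C8'' (carrying the other flavone) and its neighbour C7'' (carrying OMe) are the two carbons of a methoxyalkyne on C6. C6'', C5'' (O), C4a'' and C8a'' (O) are the four ring carbons of 3-ethoxycyclobut-2-enone.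
3. The alkyne is cut at C6–C(sp), back to a 6-iodoflavone obtained from genkwanin.
4. Forward: the 6-linked flavone is bought complete and carried as a spectator; C6 is iodinated and alkynylated, ring A'' is grown on the alkyne by benzannulation, and ring C'' is closed last on the new phenol.
5. Stereochemistry: there is no stereocentre; the hindered 6–8'' axis forms without control.

Key step: step 5

Remark on the chemistry: the target is drawn without a descriptor for the biaryl axis, so it is taken to be wanted as the racemate with respect to that axis.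

**Route**

Step 1
Reactants: 1 genkwanin (5,4'-dihydroxy-7-methoxyflavone)
Product: 2 4'-(benzyloxy)-5-hydroxy-7-methoxyflavone
Conditions: BnBr (1.1 equiv), K2CO3 (1.5 equiv), DMF, rt
Reagents that add atoms: benzyl bromide, BrCc1ccccc1
Why: Williamson etherification should take the free, more acidic 4'-hydroxyl, because the 5-hydroxyl is hydrogen-bonded to the C4 carbonyl and is not alkylated by K2CO3 at room temperature.

Step 2
Reactants: 2 4'-(benzyloxy)-5-hydroxy-7-methoxyflavone
Product: 3 4'-(benzyloxy)-5-hydroxy-6-iodo-7-methoxyflavone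
Conditions: BnNMe3 ICl2 (1.1 equiv), CaCO3, CH2Cl2/MeOH, rt
Reagents that add atoms: benzyltrimethylammonium dichloroiodate, C[N+](C)(C)Cc1ccccc1.Cl[I-]Cl
Why: Electrophilic aromatic iodination should go ortho to the free 5-hydroxyl, at C6, as is known for 5-hydroxy-7-alkoxyflavones with this reagent (5-O-alkyl flavones iodinate at C8 instead, which is why iodination precedes methylation), while CaCO3 takes up the HCl.

Step 3
Reactants: 3 4'-(benzyloxy)-5-hydroxy-6-iodo-7-methoxyflavone
Product: 4 4'-(benzyloxy)-6-iodo-5,7-dimethoxyflavone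
Conditions: Me2SO4, K2CO3, acetone, reflux
Reagents that add atoms: dimethyl sulfate, COS(=O)(=O)OC
Why: Williamson O-methylation under forcing conditions overcomes the chelation of the 5-hydroxyl and caps a phenol that would otherwise add across the neighbouring ynol ether in the next steps.

Step 4
Reactants: 4 4'-(benzyloxy)-6-iodo-5,7-dimethoxyflavone; 5 chloroacetaldehyde dimethyl acetal
Product: 8 4'-(benzyloxy)-5,7-dimethoxy-6-(methoxyethynyl)flavone, via lithium methoxyacetylide 6 (not isolated), via methoxyethynylzinc chloride 7 (not isolated)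
Conditions: 5 (2 equiv), LiNEt2 (6 equiv), THF, 0 °C; ZnCl2 (4 equiv), 0 °C to rt; then 4, Pd(PPh3)4 (5 mol %), THF, rt to 45 °C; NaHCO3 work-up, Et3N-deactivated silica
Reagents that add atoms: none
Why: Negishi coupling of an alkynylzinc chloride with an aryl iodide, in which the acetylide comes from the acetal by two eliminations and a deprotonation, zinc tames it so that the pyranone carbonyl is spared, and the slim alkynyl group can be delivered to the doubly ortho-substituted C6.

Step 5
Reactants: 8 4'-(benzyloxy)-5,7-dimethoxy-6-(methoxyethynyl)flavone; 9 3-ethoxycyclobut-2-enone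
Product: 14 4'-(benzyloxy)-6-(4-ethoxy-2-hydroxy-6-methoxyphenyl)-5,7-dimethoxyflavone, via 3-ethoxyvinylketene 10 (not isolated), via cyclobutenone adduct 11 (not isolated), via dienylketene 12 (not isolated), via cyclohexadienone tautomer 13 (not isolated)
Conditions: 9 (2.5 equiv, in portions), toluene (degassed, base-washed glassware), 80 °C then 110 °C; then K2CO3, MeOH, rt
Reagents that add atoms: none
Why: Thermal four-electron electrocyclic opening of 9 gives vinylketene 10, whose ketene carbon (future C8a'') is attacked by the aryl-bearing alkyne carbon of 8 (future C8''), the carbon that the methoxy group makes nucleophilic, so that a regioselective (2+2) cycloaddition also joins C7'' to C6'' and gives cyclobutenone 11. Four-electron opening of 11 to dienylketene 12 and six-electron electrocyclic closure, the mode by which the six-membered ring A'' is closed, re-form the C4a''–C8a'' bond, and tautomerisation of dienone 13 delivers phenol 14. This is the Danheiser benzannulation of cyclobutenones with alkoxyalkynes, here with an aryl-substituted methoxyalkyne and an alkoxy-substituted cyclobutenone, a pairing that is expected to work but has not been tried on so hindered a case. No stereocentre is created (the one in 11 is transient) and the new tetra-ortho-substituted axis forms as the racemate. The only selectivity needed is the sense of the ketene–alkyne union, which the polarisation of the ynol ether secures and which places OMe on C7'', H on C6'', OEt on C5'' and the single free OH on C8a''. The linear alkyne holds the reacting carbons clear of the flanking 5- and 7-methoxy groups, a methoxy ynol ether has no beta-hydrogen for retro-ene loss of an alkene, and the methanolic K2CO3 treatment returns any phenol that surplus ketene has O-acylated.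

Step 6
Reactants: 14 4'-(benzyloxy)-6-(4-ethoxy-2-hydroxy-6-methoxyphenyl)-5,7-dimethoxyflavone
Product: 17 6-(3-acetyl-4-ethoxy-2-hydroxy-6-methoxyphenyl)-4'-(benzyloxy)-5,7-dimethoxyflavone, via aryl acetate 15 (not isolated), via difluoroboron chelate 16 (not isolated)
Conditions: Ac2O (2 equiv), BF3·OEt2 (4 equiv), ClCH2CH2Cl, rt to 70 °C; then NaOAc, MeOH/H2O, 50 °C
Reagents that add atoms: acetic anhydride, CC(=O)OC(C)=O
Why: O-acetylation followed by BF3-mediated Fries rearrangement should end at the one free ortho position, C4a'', because only the ortho-hydroxy ketone is held as a six-membered difluoroboron chelate, as in the standard preparation of 2-hydroxy-4,6-dialkoxyacetophenones from 3,5-dialkoxyphenols.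

Step 7
Reactants: 17 6-(3-acetyl-4-ethoxy-2-hydroxy-6-methoxyphenyl)-4'-(benzyloxy)-5,7-dimethoxyflavone; 18 4-(benzyloxy)benzoyl chloride
Product: 19 1-{3-[4'-(benzyloxy)-5,7-dimethoxyflavon-6-yl]-6-ethoxy-2-hydroxy-4-methoxyphenyl}-3-[4-(benzyloxy)phenyl]propane-1,3-dione
Conditions: LiN(SiMe3)2 (4 equiv), THF, −78 to −10 °C; 18 (1.1 equiv), −78 °C to rt; aq. NH4Cl
Reagents that add atoms: none
Why: The lithium phenoxide-enolate dianion is aroylated at carbon by the acid chloride, a Claisen-type condensation that is the one-flask form of the Baker–Venkataraman route to 2-hydroxyaryl 1,3-diketones (any O-aroyl ester rearranges to the same diketone under the excess base), and the hindered silylamide does not open the existing pyranone.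

Step 8
Reactants: 19 the 1,3-diketone of step 7
Product: 20 4',4'''-bis(benzyloxy)-5''-ethoxy-5,7,7''-trimethoxy-6,8''-biflavone
Conditions: TsOH·H2O (20 mol %), toluene, 100 °C, Dean–Stark
Reagents that add atoms: none
Why: Acid-catalysed cyclodehydration of a 2-hydroxyaryl 1,3-diketone, the standard flavone closure, in which the only free phenol (on C8a'') adds 6-exo-trig to the aroyl carbonyl and water is lost, so that only the 8''-linked pyranone can form.

Step 9
Reactants: 20 4',4'''-bis(benzyloxy)-5''-ethoxy-5,7,7''-trimethoxy-6,8''-biflavone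
Product: 21 DMGF (4',4''',5,5''-tetrahydroxy-7,7''-dimethoxy-6,8''-biflavone)
Conditions: BCl3 (12 equiv), C6HMe5 (6 equiv), CH2Cl2, −78 °C to rt; MeOH, then aq. HCl
Reagents that add atoms: none
Why: BCl3 ether cleavage, in which chelation to each C4 carbonyl activates the peri O5 methyl and O5'' ethyl groups for loss as alkyl chlorides, the benzyl ethers are cleaved with pentamethylbenzene trapping the benzyl cation, and the non-chelated 7- and 7''-methoxy groups are left in place.

**Compound list**

1 | genkwanin (5,4'-dihydroxy-7-methoxyflavone) | COc1cc(O)c2c(=O)cc(-c3ccc(O)cc3)oc2c1 | starting material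
2 | 4'-(benzyloxy)-5-hydroxy-7-methoxyflavone | COc1cc(O)c2c(=O)cc(-c3ccc(OCc4ccccc4)cc3)oc2c1 | intermediate
3 | 4'-(benzyloxy)-5-hydroxy-6-iodo-7-methoxyflavone | COc1cc2oc(-c3ccc(OCc4ccccc4)cc3)cc(=O)c2c(O)c1I | intermediate
4 | 4'-(benzyloxy)-6-iodo-5,7-dimethoxyflavone | COc1cc2oc(-c3ccc(OCc4ccccc4)cc3)cc(=O)c2c(OC)c1I | intermediate
5 | chloroacetaldehyde dimethyl acetal | COC(CCl)OC | starting material
6 | lithium methoxyacetylide | [Li]C#COC | intermediate
7 | methoxyethynylzinc chloride | COC#C[Zn]Cl | intermediate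
8 | 4'-(benzyloxy)-5,7-dimethoxy-6-(methoxyethynyl)flavone | COC#Cc1c(OC)cc2oc(-c3ccc(OCc4ccccc4)cc3)cc(=O)c2c1OC | intermediate
9 | 3-ethoxycyclobut-2-enone | CCOC1=CC(=O)C1 | starting material
10 | 3-ethoxybuta-1,3-dien-1-one (3-ethoxyvinylketene) | C=C(OCC)C=C=O | intermediate
11 | 4'-(benzyloxy)-6-[3-(1-ethoxyvinyl)-2-methoxy-4-oxocyclobut-1-en-1-yl]-5,7-dimethoxyflavone (racemic) | O=C1C(C(=C)OCC)C(OC)=C1c1c(OC)cc2oc(-c3ccc(OCc4ccccc4)cc3)cc(=O)c2c1OC | intermediate
12 | 4'-(benzyloxy)-6-(5-ethoxy-3-methoxy-1-oxohexa-1,3,5-trien-2-yl)-5,7-dimethoxyflavone (ketene carbon and ethoxyvinyl group cis on the central double bond) | O=C=C(c1c(OC)cc2oc(-c3ccc(OCc4ccccc4)cc3)cc(=O)c2c1OC)/C(OC)=C\C(=C)OCC | intermediate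
13 | 4'-(benzyloxy)-6-(4-ethoxy-2-methoxy-6-oxocyclohexa-1,3-dien-1-yl)-5,7-dimethoxyflavone | O=C1CC(OCC)=CC(OC)=C1c1c(OC)cc2oc(-c3ccc(OCc4ccccc4)cc3)cc(=O)c2c1OC | intermediate
14 | 4'-(benzyloxy)-6-(4-ethoxy-2-hydroxy-6-methoxyphenyl)-5,7-dimethoxyflavone (racemic axis) | COc1cc2oc(-c3ccc(OCc4ccccc4)cc3)cc(=O)c2c(OC)c1-c1c(OC)cc(OCC)cc1O | intermediate
15 | 6-(2-acetoxy-4-ethoxy-6-methoxyphenyl)-4'-(benzyloxy)-5,7-dimethoxyflavone | COc1cc2oc(-c3ccc(OCc4ccccc4)cc3)cc(=O)c2c(OC)c1-c1c(OC)cc(OCC)cc1OC(C)=O | intermediate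
16 | difluoroboron chelate of 17 (BF2 bridging the C8a'' phenolate oxygen and the acetyl oxygen) | COc1cc2oc(-c3ccc(OCc4ccccc4)cc3)cc(=O)c2c(OC)c1-c1c(OC)cc(OCC)c2c1O[B-](F)(F)[O+]=C2C | intermediate
17 | 6-(3-acetyl-4-ethoxy-2-hydroxy-6-methoxyphenyl)-4'-(benzyloxy)-5,7-dimethoxyflavone | COc1cc2oc(-c3ccc(OCc4ccccc4)cc3)cc(=O)c2c(OC)c1-c1c(OC)cc(OCC)c(C(C)=O)c1O | intermediate
18 | 4-(benzyloxy)benzoyl chloride | O=C(Cl)c1ccc(OCc2ccccc2)cc1 | starting material
19 | 1-{3-[4'-(benzyloxy)-5,7-dimethoxyflavon-6-yl]-6-ethoxy-2-hydroxy-4-methoxyphenyl}-3-[4-(benzyloxy)phenyl]propane-1,3-dione (drawn as the diketo form) | COc1cc2oc(-c3ccc(OCc4ccccc4)cc3)cc(=O)c2c(OC)c1-c1c(OC)cc(OCC)c(C(=O)CC(=O)c2ccc(OCc3ccccc3)cc2)c1O | intermediate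
20 | 4',4'''-bis(benzyloxy)-5''-ethoxy-5,7,7''-trimethoxy-6,8''-biflavone | COc1cc2oc(-c3ccc(OCc4ccccc4)cc3)cc(=O)c2c(OC)c1-c1c(OC)cc(OCC)c2c(=O)cc(-c3ccc(OCc4ccccc4)cc3)oc12 | intermediate
21 | DMGF, 4',4''',5,5''-tetrahydroxy-7,7''-dimethoxy-6,8''-biflavone (racemic axis) | COc1cc2oc(-c3ccc(O)cc3)cc(=O)c2c(O)c1-c1c(OC)cc(O)c2c(=O)cc(-c3ccc(O)cc3)oc12 | target

**Count and risks**

Total step count: 9. Longest linear sequence: 9 steps, from genkwanin 1 to 21.

Steps most likely to fail:

1. Step 5. Approach of the ketene to the aryl-bearing alkyne carbon is shielded by two ortho methoxy groups, so self-condensation of the vinylketene or hydration of the ynol ether may outrun the cycloaddition. The fallback sets out from 4 and returns at 17, replacing steps 5 and 6.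
   - Miyaura borylation of 4 (B2pin2, PdCl2(dppf), KOAc, dioxane, 90 °C) would give 4'-(benzyloxy)-5,7-dimethoxy-6-(4,4,5,5-tetramethyl-1,3,2-dioxaborolan-2-yl)flavone F1.
   - Commercial 2',6'-dihydroxy-4'-methoxyacetophenone would be mono-O-ethylated (EtI, K2CO3, acetone; the second hydroxyl stays chelated) to 1-(2-ethoxy-6-hydroxy-4-methoxyphenyl)ethanone F2.
   - F2 would be iodinated ortho to its free hydroxyl (BnNMe3 ICl2, CaCO3, CH2Cl2/MeOH) to 1-(6-ethoxy-2-hydroxy-3-iodo-4-methoxyphenyl)ethanone F3.
   - Suzuki–Miyaura coupling of F1 with F3 (Pd(OAc)2, SPhos, K3PO4, toluene/H2O, 90 °C) would form the C6–C8'' bond directly and give 17, and the route continues at step 7.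

2. Step 4. Oxidative addition at the doubly ortho-substituted iodide may be slow, the pyranone may be attacked before transmetalation to zinc is complete, and the ynol ether may be hydrated by zinc salts during coupling and work-up. The fallback sets out from 4 and from acetylide 6 and returns at 8.
   - Acetylide 6 would be quenched with Bu3SnCl and the product distilled as tributyl(methoxyethynyl)stannane F4.
   - Stille coupling of F4 with 4 (Pd(PPh3)4, CuI 10 mol %, DMF, 50 °C) under neutral, salt-free conditions would give 8.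

3. Step 6. The Lewis acid may strip the 4'-benzyl group, and the acetyl group may migrate to C6'' (para to the hydroxyl) instead of C4a''. The fallback sets out from 14 and returns at 17.
   - Ortho-specific formylation through the magnesium phenoxide (MgCl2, Et3N, paraformaldehyde, MeCN, reflux) would give 4'-(benzyloxy)-6-(4-ethoxy-3-formyl-2-hydroxy-6-methoxyphenyl)-5,7-dimethoxyflavone F5.
   - Aldehyde-selective methyl transfer with MeTi(OiPr)3 (2.2 equiv, THF, −40 to 0 °C), which leaves the pyranone carbonyl alone, would give 4'-(benzyloxy)-6-[4-ethoxy-2-hydroxy-3-(1-hydroxyethyl)-6-methoxyphenyl]-5,7-dimethoxyflavone F6 as a mixture of diastereomers that does not matter.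
   - Oxidation of the benzylic carbinol (MnO2, CH2Cl2, rt) would give 17.

**Further compounds**

F1 | step 5 | 4'-(benzyloxy)-5,7-dimethoxy-6-(4,4,5,5-tetramethyl-1,3,2-dioxaborolan-2-yl)flavone | COc1cc2oc(-c3ccc(OCc4ccccc4)cc3)cc(=O)c2c(OC)c1B1OC(C)(C)C(C)(C)O1
F2 | step 5 | 1-(2-ethoxy-6-hydroxy-4-methoxyphenyl)ethanone | CCOc1cc(OC)cc(O)c1C(C)=O
F3 | step 5 | 1-(6-ethoxy-2-hydroxy-3-iodo-4-methoxyphenyl)ethanone | CCOc1cc(OC)c(I)c(O)c1C(C)=O
F4 | step 4 | tributyl(methoxyethynyl)stannane | CCCC[Sn](CCCC)(CCCC)C#COC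
F5 | step 6 | 4'-(benzyloxy)-6-(4-ethoxy-3-formyl-2-hydroxy-6-methoxyphenyl)-5,7-dimethoxyflavone | COc1cc2oc(-c3ccc(OCc4ccccc4)cc3)cc(=O)c2c(OC)c1-c1c(OC)cc(OCC)c(C=O)c1O
F6 | step 6 | 4'-(benzyloxy)-6-[4-ethoxy-2-hydroxy-3-(1-hydroxyethyl)-6-methoxyphenyl]-5,7-dimethoxyflavone (mixture of diastereomers) | COc1cc2oc(-c3ccc(OCc4ccccc4)cc3)cc(=O)c2c(OC)c1-c1c(OC)cc(OCC)c(C(C)O)c1O
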